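**Retrosynthetic overview**
- Key cut, made last: the C2–C1' bond. The flavone comes from 5,7,8-trimethoxychromone (free C2–H) and 2,3,4-trimethoxyphenylboronic acid by an oxidative Heck-type C–H arylation on divalent palladium. This avoids the chalcone and Baker–Venkataraman routes.
- Ring C (pyranone): the O1–C2 and C2–C3 bonds come from an o-hydroxyacetophenone plus one carbon delivered by DMF-DMA (enaminone closure).
- The o-hydroxyacetophenone comes from symmetric 1,2,3,5-tetramethoxybenzene by Friedel–Crafts acetylation. Chelation-controlled loss of the doubly flanked O-methyl fixes the 5,7,8 pattern over the 5,6,7 pattern.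
- Ring order: ring A is bought, ring C is built on it, and ring B is bought as the boronic acid and attached last.

Assumption: the target has no stereocentre and no stable chiral axis, so it is achiral and "single enantiomer" needs no action. The only stereodescriptors in the route are E-alkene marks on intermediates.

**Step 1**
Reactants: 1 1,2,3,5-tetramethoxybenzene
Product: 3 2'-hydroxy-3',4',6'-trimethoxyacetophenone, via 2',3',4',6'-tetramethoxyacetophenone 2 (not isolated)
Conditions: AcCl (1.2 equiv), AlCl3 (2.5 equiv), CH2Cl2, 0 °C to 40 °C, 6 h; then ice/2 M HCl
Reagents that add atoms: acetyl chloride, CC(=O)Cl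
Why: Friedel–Crafts acylation takes one of the two equivalent free positions of the symmetric electron-rich arene, and AlCl3 held by the new carbonyl then cleaves the 2'-OMe selectively (chelation-controlled aryl methyl ether cleavage), because that group is flanked on both sides, twisted out of plane and the most Lewis basic, while the resulting chelated phenoxide ties up the carbonyl and protects the 6'-OMe; no stereocentre is formed.

**Step 2**
Reactants: 3 2'-hydroxy-3',4',6'-trimethoxyacetophenone
Product: 5 5,7,8-trimethoxychromone (5,7,8-trimethoxy-4H-chromen-4-one), via enaminone 4 (not isolated)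
Conditions: DMF-DMA (2.5 equiv), toluene, 100 °C, 4 h; evaporate; AcOH, 110 °C, 2 h
Reagents that add atoms: N,N-dimethylformamide dimethyl acetal (DMF-DMA), COC(OC)N(C)C
Why: Aminomethylenation of the methyl ketone by the formamide acetal gives the push–pull E-enaminone, and in hot acetic acid the phenol adds to the protonated vinylogous amide (6-endo oxa-Michael addition) and expels dimethylamine, closing ring C by the enaminone route to chromones; no stereocentre is formed.

**Step 3**
Reactants: 5 5,7,8-trimethoxychromone; 6 (2,3,4-trimethoxyphenyl)boronic acid
Product: 7 2',3',4',5,7,8-hexamethoxyflavone (target)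
Conditions: 6 (2.5 equiv, three portions), Pd(OAc)2 (10 mol %), 5-nitro-1,10-phenanthroline (12 mol %), O2 (1 atm), DMF, 90 °C, 24 h
Reagents that add atoms: none
Why: In this oxidative boron-Heck reaction (Heck-type C2–H arylation of a chromone), boron-to-palladium transmetalation is followed by migratory insertion into the polarised C2=C3 bond, placing aryl on the β-carbon C2 and palladium on C3, then enolate-type face exchange allows syn β-hydride elimination to restore the pyranone, and O2 returns zerovalent palladium to divalent palladium in the non-acidic polar medium that disfavours protonolysis; no stereocentre remains.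

**Compound list**
1 | 1,2,3,5-tetramethoxybenzene | COc1cc(OC)c(OC)c(OC)c1 | starting material
2 | 2',3',4',6'-tetramethoxyacetophenone | CC(=O)c1c(OC)cc(OC)c(OC)c1OC | intermediate
3 | 2'-hydroxy-3',4',6'-trimethoxyacetophenone | CC(=O)c1c(OC)cc(OC)c(OC)c1O | intermediate
4 | (E)-3-(dimethylamino)-1-(2-hydroxy-3,4,6-trimethoxyphenyl)prop-2-en-1-one (enaminone) | CN(C)/C=C/C(=O)c1c(OC)cc(OC)c(OC)c1O | intermediate
5 | 5,7,8-trimethoxy-4H-chromen-4-one (5,7,8-trimethoxychromone) | O=c1ccoc2c(OC)c(OC)cc(OC)c12 | intermediate
6 | (2,3,4-trimethoxyphenyl)boronic acid | COc1ccc(B(O)O)c(OC)c1OC | starting material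
7 | 2',3',4',5,7,8-hexamethoxyflavone | COc1ccc(-c2cc(=O)c3c(OC)cc(OC)c(OC)c3o2)c(OC)c1OC | target

**Total step count:** 3
**Longest linear sequence:** 3 (1 to 3 to 5 to 7; 6 is bought)

**Steps most likely to fail**

Step 3 carries the highest risk. The ortho-methoxy boronic acid can protodeboronate or homocouple, and the electron-rich chromone may insert slowly. The fallback sets out from 3 and comes back to the route at 7. Claisen–Schmidt condensation of 3 with commercial 2,3,4-trimethoxybenzaldehyde (KOH, EtOH, rt) gives (E)-2'-hydroxy-2,3,3',4,4',6'-hexamethoxychalcone F1. Catalytic I2 in DMSO at 130 °C then cyclises and dehydrogenates it to 7. This builds ring C around ring B and needs neither 5 nor 6.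

Step 1 is the next risk. Over-demethylation or a mixture of phenols can arise under hot AlCl3. The fallback sets out from 1 and comes back to the route at 3.
- Directed ortho-lithiation between the 3- and 5-methoxy groups (n-BuLi, TMEDA, THF, 0 °C) gives (2,3,4,6-tetramethoxyphenyl)lithium F2.
- F2 is acylated with N-methoxy-N-methylacetamide (−78 °C to rt, aqueous NH4Cl quench) to give 2, which is isolated and purified here.
- A separate mono-demethylation with BCl3 (1.1 equiv, CH2Cl2, −78 °C to 0 °C) then gives 3.

C–C bond formation and ether cleavage are thus decoupled, and no acidic acylation is used.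

Step 2 is the lowest risk. The acetal may O-methylate the phenol, or ring closure may be incomplete. The fallback sets out from 3 and comes back to the route at 5. Claisen formylation of the methyl ketone (NaH, ethyl formate, THF, 0 °C to rt) gives 2-hydroxy-5,7,8-trimethoxychroman-4-one F3, the racemic ring-closed hemiacetal of the β-ketoaldehyde. Catalytic p-TsOH in toluene at 80 °C dehydrates it to 5.

**Further compounds**
F1 | step 3 | (E)-2'-hydroxy-2,3,3',4,4',6'-hexamethoxychalcone | COc1ccc(/C=C/C(=O)c2c(OC)cc(OC)c(OC)c2O)c(OC)c1OC
F2 | step 1 | (2,3,4,6-tetramethoxyphenyl)lithium | [Li]c1c(OC)cc(OC)c(OC)c1OC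
F3 | step 2 | 2-hydroxy-5,7,8-trimethoxychroman-4-one (racemic hemiacetal) | OC1CC(=O)c2c(OC)cc(OC)c(OC)c2O1
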